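**Retrosynthetic overview**
1. The C11=C12 enone is made by Wittig olefination of a C11 aldehyde on a finished ring B; O6 acetylation and removal of the O7/O8 silyl ethers follow.
2. Ring B oxygens: 6α-OH and 5α-H come from α-face hydroboration of C5=C6, 7β-OH from Luche reduction of the C7 ketone, and 8β-CH3 then 8α-OH from the C7/C8 enolate.
3. Ring B (C5–C6–C7–C8–C9–C10) is built by a Michael–aldol annulation that forms C9–C10 and then C5=C6, joining the (S)-1-phenylethylamine imine of racemic 2,2,6-trimethylcyclohexanone (ring A) to methyl (E)-4-oxopent-2-enoate (C6–C9 plus C11).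
4. Feature used: in the ring A ketone the carbonyl carbon is C5 and C10 is its only enolisable carbon (C4 is quaternary), so one enamine forms and both ketone enantiomers converge on one C10 configuration.
5. Ring order: ring A is purchased; ring B is closed in step 2.

Key step: step 2

Remark on the chemistry: positions follow labdane numbering (ring A = C1–C5 and C10; ring B = C5–C10; C11 on C9; side chain C11=C12–C13(=O)–C14). β is the face of the C10 methyl group, α the opposite face. The two C10 epimers of imine 3 are assumed to interconvert through the enamine under the conditions of step 2.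

**Step 1**
Reactants: 1 2,2,6-trimethylcyclohexanone (racemic); 2 (S)-1-phenylethylamine
Product: 3 N-[(1S)-1-phenylethyl]-2,2,6-trimethylcyclohexan-1-imine (both C10 epimers)
Conditions: TiCl4 (0.55 equiv), Et3N (3 equiv), PhMe, 0 → 80 °C; filtered and used crude
Reagents that add atoms: (S)-1-phenylethylamine (2), C[C@H](N)c1ccccc1
Why: TiCl4-mediated ketimine condensation, in which the oxophilic chloride activates the hindered C5 carbonyl and binds the water formed; C10 is left unset on purpose because both epimers feed the same enamine in step 2.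

**Step 2**
Reactants: 3 N-[(1S)-1-phenylethyl]-2,2,6-trimethylcyclohexan-1-imine; 4 methyl (E)-4-oxopent-2-enoate
Product: 7 bicyclic enone ester methyl (1S,8aR)-5,5,8a-trimethyl-3-oxo-1,2,3,5,6,7,8,8a-octahydronaphthalene-1-carboxylate, via Michael adduct imine 5 (not isolated), via diketo ester 6 (not isolated)
Conditions: (i) 4 (1.2 equiv), THF, 20 → 45 °C; (ii) 10% aq AcOH, 20 °C, phase separation and solvent switch; (iii) TsOH·H2O (0.2 equiv), PhMe, reflux, azeotropic removal of water
Reagents that add atoms: methyl (E)-4-oxopent-2-enoate (4), COC(=O)/C=C/C(C)=O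
Why: The two C10 epimers of imine 3 share one secondary enamine (C5=C10; C4 has no hydrogen), which should add through C10 to C9 of 4 in a six-membered aza-ene-like transition state that passes N–H to C8, the closest known reaction type being the deracemising Michael addition of 1-phenylethylamine imines of 2-alkylcyclohexanones followed by Robinson-type cyclodehydration. Aqueous acetic acid then hydrolyses imine 5 and releases the amine, and under acid catalysis the C6 methyl enol of diketo ester 6 attacks the C5 carbonyl in a 6-(enolendo)-exo-trig aldol closure of ring B, dehydration giving the C5=C6–C7=O enone (the water oxygen placed on C5 leaves again). C10 is controlled by the phenylethyl stereocentre: the acceptor approaches the enamine face away from the phenyl group, the sense that for the (S)-amine corresponds to the 10β-methyl series. C9 is controlled by the compact arrangement of the (E)-acceptor, acetyl group over nitrogen and ester pointing outward, which puts H9 anti to the C10 methyl group (9β-ester); because equilibration at C9 is not expected to favour this epimer reliably, no basic operation is included. The step needs attack at the ester-bearing alkene carbon, secured because the ketone is the stronger activating group and attack occurs β to it, and closure of C6 onto C5 instead of Claisen closure onto the C11 ester, secured by acid instead of alkoxide catalysis. For the internal proton transfer the enamine must place its N-substituent beside the C4 gem-dimethyl group, which is the main uncertainty and is offset by the high electrophilicity of the doubly activated acceptor.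

**Step 3**
Reactants: 7 bicyclic enone ester
Product: 8 methyl 8-methyl-7-oxo-Δ5 ester (9β-CO2CH3, 10β-CH3; C8 epimers)
Conditions: LiN(iPr)2 (1.1 equiv, commercial solution), THF, −78 °C; MeI (1.5 equiv), −78 → −20 °C
Reagents that add atoms: iodomethane, CI
Why: Kinetic enolate alkylation, C8 being the only enolisable carbon of the C7 ketone (C6 is vinylic, C4 and C10 carry no γ-hydrogen) and far more acidic than the ester α-position C9; the C8 configuration is immaterial because step 4 erases it.

**Step 4**
Reactants: 8 methyl 8-methyl-7-oxo-Δ5 ester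
Product: 9 methyl 8α-hydroxy-8β-methyl-7-oxo-Δ5 ester (9β-CO2CH3, 10β-CH3)
Conditions: KN(SiMe3)2 (1.2 equiv), THF, −78 °C; 2-(phenylsulfonyl)-3-phenyloxaziridine (1.3 equiv), −78 °C; AcOH quench at −78 °C
Reagents that add atoms: 2-(phenylsulfonyl)-3-phenyloxaziridine, O=S(=O)(N1OC1c1ccccc1)c1ccccc1
Why: Enolate hydroxylation with an N-sulfonyloxaziridine, in which the tetrasubstituted C7=C8 potassium enolate should take oxygen on the α face, away from the axial C10 methyl group (1,3 to C8) and the β-oriented ester on C9, leaving 8α-OH and 8β-CH3.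

**Step 5**
Reactants: 9 methyl 8α-hydroxy-8β-methyl-7-oxo-Δ5 ester
Product: 10 methyl 7β,8α-dihydroxy-8β-methyl-Δ5 ester
Conditions: NaBH4 (1.0 equiv), CeCl3·7H2O (1.0 equiv), MeOH, −78 → −20 °C
Reagents that add atoms: none
Why: Luche 1,2-reduction, in which hydride should enter C7 from the α face, anti to the pseudoaxial 8β-methyl group (the sense in which 10β-methyl Δ4-3-keto steroids give equatorial allylic alcohols), to give the 7β-alcohol without touching the ester or C5=C6.

**Step 6**
Reactants: 10 methyl 7β,8α-dihydroxy-8β-methyl-Δ5 ester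
Product: 11 methyl 7β,8α-bis(triethylsilyloxy)-8β-methyl-Δ5 ester
Conditions: Et3SiOTf (3 equiv), 2,6-lutidine (4 equiv), CH2Cl2, −78 → 20 °C
Reagents that add atoms: triethylsilyl trifluoromethanesulfonate, CC[Si](CC)(CC)OS(=O)(=O)C(F)(F)F
Why: Silyl ether formation with a silyl triflate, reactive enough for the tertiary C8 hydroxyl as well as the allylic C7 hydroxyl; O7 is masked so that only O6 is acetylated later, and O8 so that the later C11 aldehyde is not a free β-hydroxy aldehyde.

**Step 7**
Reactants: 11 methyl 7β,8α-bis(triethylsilyloxy)-8β-methyl-Δ5 ester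
Product: 12 C11 primary alcohol, 7β,8α-bis(triethylsilyloxy)-Δ5
Conditions: LiAlH4 (2 equiv), THF, 0 → 20 °C; H2O
Reagents that add atoms: none
Why: Hydride reduction of the hindered methyl ester to the primary alcohol with LiAlH4, to which the triethylsilyl ethers and the isolated trisubstituted alkene are inert.

**Step 8**
Reactants: 12 C11 primary alcohol, 7β,8α-bis(triethylsilyloxy)-Δ5
Product: 13 6α,11-diol, 5α-H, 7β,8α-bis(triethylsilyloxy)
Conditions: BH3·THF (4 equiv), THF, 0 → 20 °C; then 3 M NaOH, 30% H2O2, 0 °C (short contact)
Reagents that add atoms: hydrogen peroxide, OO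
Why: Hydroboration–oxidation, in which boron should add to the less substituted C6 and hydrogen to C5, syn and on the α face because the β face is closed by the axial C10 and C4 methyl groups and the 7β-silyloxy group, setting 5α-H (trans ring fusion) and, after oxidation with retention, 6α-OH.

**Step 9**
Reactants: 13 6α,11-diol
Product: 14 C11 aldehyde, 6α-OH, 7β,8α-bis(triethylsilyloxy) (9β-CHO)
Conditions: TEMPO (0.2 equiv), PhI(OAc)2 (1.2 equiv), CH2Cl2, 20 °C
Reagents that add atoms: none
Why: Nitroxyl-catalysed alcohol oxidation, which should take the primary C11 alcohol in preference to the more shielded secondary 6α-alcohol and stop at the aldehyde under non-basic conditions that spare C9.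

**Step 10**
Reactants: 14 C11 aldehyde; 15 1-(triphenylphosphoranylidene)propan-2-one
Product: 16 (E)-enone, 6α-OH, 7β,8α-bis(triethylsilyloxy)
Conditions: 15 (3 equiv), PhMe, 100 °C
Reagents that add atoms: 1-(triphenylphosphoranylidene)propan-2-one (15), CC(=O)C=P(c1ccccc1)(c1ccccc1)c1ccccc1
Why: Wittig olefination with a stabilised acyl ylide, which should give the (E)-C11=C12 enone under essentially neutral conditions that tolerate the free C6 hydroxyl and leave C9 untouched.

**Step 11**
Reactants: 16 (E)-enone, 6α-OH
Product: 17 (E)-enone, 6α-acetate, 7β,8α-bis(triethylsilyloxy)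
Conditions: Ac2O (3 equiv), DMAP (0.2 equiv), pyridine, 20 → 40 °C
Reagents that add atoms: acetic anhydride, CC(=O)OC(C)=O
Why: DMAP-catalysed acylation of the only free hydroxyl group, the equatorial 6α-OH.

**Step 12**
Reactants: 17 (E)-enone, 6α-acetate, 7β,8α-bis(triethylsilyloxy)
Product: 18 target CNP0136046.1
Conditions: HF·pyridine, pyridine, THF, 0 → 20 °C
Reagents that add atoms: none
Why: Fluoride-mediated silyl ether cleavage under mildly acidic conditions, which should remove both triethylsilyl groups without hydrolysing or shifting the C6 acetate and without affecting the enone.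

**Compound list**
1 | 2,2,6-trimethylcyclohexanone (racemic) | CC1CCCC(C)(C)C1=O | starting material
2 | (S)-1-phenylethylamine | C[C@H](N)c1ccccc1 | starting material
3 | N-[(1S)-1-phenylethyl]-2,2,6-trimethylcyclohexan-1-imine (both C10 epimers) | C[C@H](N=C1C(C)CCCC1(C)C)c1ccccc1 | intermediate
4 | methyl (E)-4-oxopent-2-enoate | COC(=O)/C=C/C(C)=O | starting material
5 | Michael adduct imine, methyl (2S)-4-oxo-2-[(1R)-1,3,3-trimethyl-2-{[(1S)-1-phenylethyl]imino}cyclohexyl]pentanoate | C[C@H](N=C1C(C)(C)CCC[C@]1(C)[C@H](CC(C)=O)C(=O)OC)c1ccccc1 | intermediate (not isolated)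
6 | diketo ester, methyl (2S)-4-oxo-2-[(1R)-1,3,3-trimethyl-2-oxocyclohexyl]pentanoate | COC(=O)[C@@H](CC(C)=O)[C@@]1(C)CCCC(C)(C)C1=O | intermediate (not isolated)
7 | bicyclic enone ester, methyl (1S,8aR)-5,5,8a-trimethyl-3-oxo-1,2,3,5,6,7,8,8a-octahydronaphthalene-1-carboxylate (9β-CO2CH3, 10β-CH3, Δ5-7-one) | COC(=O)[C@H]1CC(=O)C=C2C(C)(C)CCC[C@@]21C | intermediate
8 | methyl 8-methyl-7-oxo-Δ5 ester (9β-CO2CH3, 10β-CH3; C8 epimers) | COC(=O)[C@H]1C(C)C(=O)C=C2C(C)(C)CCC[C@@]21C | intermediate
9 | methyl 8α-hydroxy-8β-methyl-7-oxo-Δ5 ester | COC(=O)[C@H]1[C@](C)(O)C(=O)C=C2C(C)(C)CCC[C@@]21C | intermediate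
10 | methyl 7β,8α-dihydroxy-8β-methyl-Δ5 ester | COC(=O)[C@H]1[C@](C)(O)[C@@H](O)C=C2C(C)(C)CCC[C@@]21C | intermediate
11 | methyl 7β,8α-bis(triethylsilyloxy)-8β-methyl-Δ5 ester | COC(=O)[C@H]1[C@](C)(O[Si](CC)(CC)CC)[C@@H](O[Si](CC)(CC)CC)C=C2C(C)(C)CCC[C@@]21C | intermediate
12 | C11 primary alcohol, 7β,8α-bis(triethylsilyloxy)-Δ5 | OC[C@H]1[C@](C)(O[Si](CC)(CC)CC)[C@@H](O[Si](CC)(CC)CC)C=C2C(C)(C)CCC[C@@]21C | intermediate
13 | 6α,11-diol, 5α-H, 7β,8α-bis(triethylsilyloxy) | OC[C@H]1[C@](C)(O[Si](CC)(CC)CC)[C@@H](O[Si](CC)(CC)CC)[C@H](O)[C@H]2C(C)(C)CCC[C@@]21C | intermediate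
14 | C11 aldehyde, 6α-OH, 7β,8α-bis(triethylsilyloxy) | O=C[C@H]1[C@](C)(O[Si](CC)(CC)CC)[C@@H](O[Si](CC)(CC)CC)[C@H](O)[C@H]2C(C)(C)CCC[C@@]21C | intermediate
15 | 1-(triphenylphosphoranylidene)propan-2-one | CC(=O)C=P(c1ccccc1)(c1ccccc1)c1ccccc1 | starting material
16 | (E)-enone, 6α-OH, 7β,8α-bis(triethylsilyloxy) | CC(=O)/C=C/[C@H]1[C@](C)(O[Si](CC)(CC)CC)[C@@H](O[Si](CC)(CC)CC)[C@H](O)[C@H]2C(C)(C)CCC[C@@]21C | intermediate
17 | (E)-enone, 6α-acetate, 7β,8α-bis(triethylsilyloxy) | CC(=O)/C=C/[C@H]1[C@](C)(O[Si](CC)(CC)CC)[C@@H](O[Si](CC)(CC)CC)[C@H](OC(C)=O)[C@H]2C(C)(C)CCC[C@@]21C | intermediate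
18 | CNP0136046.1, (3E)-4-[(1R,2S,3S,4R,4aS,8aS)-4-acetoxy-2,3-dihydroxy-2,5,5,8a-tetramethyldecahydronaphthalen-1-yl]but-3-en-2-one (6α-OAc, 7β-OH, 8α-OH) | CC(=O)/C=C/[C@H]1[C@](C)(O)[C@@H](O)[C@H](OC(C)=O)[C@H]2C(C)(C)CCC[C@@]21C | target

**Step count**
Total: 12 steps. Longest linear sequence: 12 steps (1 → 18); compounds 2, 4 and 15 are purchased.

**Steps most likely to fail**

Step 2. The cyclodehydration may stall at the open diketone, because the C5 carbonyl is shielded by quaternary C4 and C10. Prolonged heating could then lead to retro-Michael cleavage or erosion at C9. The conjugate addition is the lesser worry because 4 is a doubly activated acceptor. The fallback sets out from diketo ester 6, isolated after the hydrolysis. Kinetic enolisation of the C6 methyl group with LiN(iPr)2 in the presence of Me3SiCl (THF, −78 °C) should give the terminal trimethylsilyl enol ether F1. TiCl4 in CH2Cl2 at −78 °C would then promote an intramolecular Mukaiyama aldol addition onto the Lewis-acid-activated C5 carbonyl, an addition in which silyl enol ethers do not attack the ester, to give the β-hydroxy ketone F2. Acid-catalysed dehydration of F2 (TsOH, PhMe, 60 °C), which can only occur towards C6, returns to the route at 7.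

Step 10. The stabilised ylide may add slowly to the C11 aldehyde, which sits between two fully substituted carbons; this leaves time for epimerisation at C9 or β-elimination of the C8 silyloxy group. The fallback sets out from 14. Methylenation with the small, fast ylide Ph3P=CH2 (from Ph3PCH3Br and KN(SiMe3)2, THF, −78 → 0 °C) should give the C9-vinyl compound F3. Cross-metathesis of F3 with excess methyl vinyl ketone (second-generation Hoveyda–Grubbs catalyst, CH2Cl2, 40 °C) should form the (E)-enone and return to the route at 16.

Step 4. The hindered tertiary C8–H may enolise incompletely, deprotonation α to the ester at C9 may compete, and the product alkoxide may undergo base-induced α-ketol rearrangement. The fallback sets out from 8 and avoids strong base. Soft enolisation with Me3SiOTf and Et3N (CH2Cl2, 0 °C) should give the trimethylsilyl dienol ether F4. Rubottom oxidation of F4 with dimethyldioxirane (acetone, −40 °C) should epoxidise the electron-rich C7=C8 bond on the α face, and work-up with citric acid in MeOH returns to the route at 9.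

**Further compounds**
F1 | step 2 | terminal trimethylsilyl enol ether of diketo ester 6 (C6=C7) | COC(=O)[C@@H](CC(=C)O[Si](C)(C)C)[C@@]1(C)CCCC(C)(C)C1=O
F2 | step 2 | β-hydroxy ketone, methyl 5-hydroxy-7-oxo bicyclic ester (C5 epimers) | COC(=O)[C@H]1CC(=O)CC2(O)C(C)(C)CCC[C@@]21C
F3 | step 10 | C9-vinyl compound, 6α-OH, 7β,8α-bis(triethylsilyloxy) | C=C[C@H]1[C@](C)(O[Si](CC)(CC)CC)[C@@H](O[Si](CC)(CC)CC)[C@H](O)[C@H]2C(C)(C)CCC[C@@]21C
F4 | step 4 | trimethylsilyl dienol ether of 8 (C5=C6, C7=C8) | COC(=O)[C@H]1C(C)=C(O[Si](C)(C)C)C=C2C(C)(C)CCC[C@@]21C
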